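## Retrosynthetic overview

1. The target comes from the fully protected aryl ketone by acetonide/TBS hydrolysis and then O-debenzylation.
2. The aryl–C(=O) bond is cut to an aryllithium (from a para-bromo aryl ether) plus 3-(TBSO)propanal, followed by oxidation. No ketone is therefore present during the enolate chemistry.
3. The bromo acetonide comes from the threo 1,3-diol, which comes from reductive removal of the auxiliary from a syn-aldol adduct.
4. The key C7–C8 bond is made by an Evans boron syn-aldol between the (R)-4-benzyloxazolidinone imide of the aryloxyacetic acid and veratraldehyde. This step sets both stereocentres.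
5. The aryloxyacetic acid comes from o-vanillin by bromination, O-alkylation, Baeyer–Villiger oxidation and benzylation. Both arenes are bought, and the only ring made is the temporary 1,3-dioxane (closed in step 9, opened in step 14).

Assumption: lignan numbering is used (C7/C8/C9 for the glycerol chain, primes for the keto-aryl unit). The SMILES reads as (7S,8S), the threo series. The transient carbinol centre of 23 is left undefined because step 13 erases it.

## Route

Step 1
Reactants: 1 2-hydroxy-3-methoxybenzaldehyde (o-vanillin)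
Product: 2 5-bromo-2-hydroxy-3-methoxybenzaldehyde
Conditions: Br2 (1.05 equiv), NaOAc (1.2 equiv), AcOH, rt, 2 h
Reagents that add atoms: bromine, BrBr
Why: Electrophilic aromatic bromination in which the free phenol directs and, with both ortho positions occupied (CHO, OMe), only its para position is attacked while NaOAc buffers the HBr.

Step 2
Reactants: 2 5-bromo-2-hydroxy-3-methoxybenzaldehyde; 3 tert-butyl bromoacetate
Product: 4 tert-butyl 2-(4-bromo-2-formyl-6-methoxyphenoxy)acetate
Conditions: K2CO3 (1.5 equiv), DMF, rt, 12 h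
Reagents that add atoms: none
Why: Williamson ether synthesis at room temperature, well below the temperatures at which 2-formylphenoxyacetates condense to benzofurans, using a bulky tert-butyl ester that resists attack by the neighbouring phenoxide freed in step 3.

Step 3
Reactants: 4 tert-butyl 2-(4-bromo-2-formyl-6-methoxyphenoxy)acetate
Product: 6 tert-butyl 2-(4-bromo-2-hydroxy-6-methoxyphenoxy)acetate, via aryl formate 5 (not isolated)
Conditions: mCPBA (1.5 equiv), CH2Cl2, rt to 40 °C; then MeOH, Et3N (cat.), rt, 30 min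
Reagents that add atoms: mCPBA (3-chloroperbenzoic acid), OOC(=O)c1cccc(Cl)c1
Why: Baeyer–Villiger (Dakin-type) oxidation in which the ortho-alkoxy aryl group migrates in the Criegee adduct to give formate 5, which is so much more labile than the tert-butyl ester that amine-catalysed methanolysis frees only the phenol.

Step 4
Reactants: 6 tert-butyl 2-(4-bromo-2-hydroxy-6-methoxyphenoxy)acetate
Product: 7 tert-butyl 2-[2-(benzyloxy)-4-bromo-6-methoxyphenoxy]acetate
Conditions: BnBr (1.2 equiv), K2CO3 (1.5 equiv), DMF, rt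
Reagents that add atoms: benzyl bromide, BrCc1ccccc1
Why: Williamson benzylation of the only acidic OH, giving a group that withstands dilute TFA, boron triflate, borohydride, n-BuLi at −78 °C and DMP and is removed at the end under neutral conditions.

Step 5
Reactants: 7 tert-butyl 2-[2-(benzyloxy)-4-bromo-6-methoxyphenoxy]acetate
Product: 8 2-[2-(benzyloxy)-4-bromo-6-methoxyphenoxy]acetic acid
Conditions: TFA/CH2Cl2 (1:4), 0 °C to rt, 2–3 h
Reagents that add atoms: none
Why: Acidolysis of the tert-butyl ester (AAL1, loss of isobutene) needs no hydroxide and leaves the aryl benzyl ether, the methyl ether and the aryl bromide untouched.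

Step 6
Reactants: 8 2-[2-(benzyloxy)-4-bromo-6-methoxyphenoxy]acetic acid; 9 (R)-4-benzyl-1,3-oxazolidin-2-one
Product: 11 (R)-4-benzyl-3-{2-[2-(benzyloxy)-4-bromo-6-methoxyphenoxy]acetyl}-1,3-oxazolidin-2-one, via mixed pivalic anhydride 10 (not isolated)
Conditions: PivCl (1.05 equiv), Et3N (2.5 equiv), THF, −20 °C, 1 h; then LiCl (1.1 equiv), 9, −20 °C to rt
Reagents that add atoms: pivaloyl chloride, CC(C)(C)C(=O)Cl (its acyl group is held only in 10 and is absent from 11)
Why: N-acylation through a mixed anhydride (LiCl/Et3N variant), in which the oxazolidinone attacks the unhindered aryloxyacetyl carbonyl rather than the pivaloyl carbonyl and the stereocentre of 9 is not touched.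

Step 7
Reactants: 11 (R)-4-benzyl-3-{2-[2-(benzyloxy)-4-bromo-6-methoxyphenoxy]acetyl}-1,3-oxazolidin-2-one; 12 3,4-dimethoxybenzaldehyde (veratraldehyde)
Product: 15 (R)-4-benzyl-3-{(2R,3S)-2-[2-(benzyloxy)-4-bromo-6-methoxyphenoxy]-3-(3,4-dimethoxyphenyl)-3-hydroxypropanoyl}-1,3-oxazolidin-2-one, via Z-boron enolate 13 (not isolated), via boron aldolate 14 (not isolated)
Conditions: Bu2BOTf (1.2 equiv), Et3N (1.5 equiv), CH2Cl2, −78 to 0 °C; 12 (1.3 equiv), −78 to 0 °C; then pH 7 buffer, MeOH, 30% H2O2, 0 °C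
Reagents that add atoms: dibutylboron triflate, CCCCB(CCCC)OS(=O)(=O)C(F)(F)F (its Bu2B unit is held only in 13 and 14 and is absent from 15)
Why: Evans boron syn-aldol in which soft enolisation gives only Z-enolate 13, which reacts through a dipole-minimised Zimmerman–Traxler chair on the face opposite the auxiliary benzyl group, so the (R)-auxiliary sets C8 (2R in 15) and C7 (3S) together in the syn (threo) relationship.

Step 8
Reactants: 15 syn-aldol adduct
Product: 17 (1S,2S)-2-[2-(benzyloxy)-4-bromo-6-methoxyphenoxy]-1-(3,4-dimethoxyphenyl)propane-1,3-diol, via hydroxy aldehyde 16 (not isolated)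
Conditions: NaBH4 (4 equiv), THF/H2O (4:1), 0 °C to rt
Reagents that add atoms: none
Why: Reductive cleavage of the imide at the more electrophilic exocyclic carbonyl, with aldehyde 16 reduced at once so that C8 does not epimerise (its descriptor changes from R to S only because CH2OH ranks below C7) and with the aryl bromide and benzyl ether inert.

Step 9
Reactants: 17 threo diol
Product: 18 (4S,5S)-5-[2-(benzyloxy)-4-bromo-6-methoxyphenoxy]-4-(3,4-dimethoxyphenyl)-2,2-dimethyl-1,3-dioxane
Conditions: Me2C(OMe)2 (5 equiv), PPTS (0.1 equiv), CH2Cl2, rt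
Reagents that add atoms: 2,2-dimethoxypropane, COC(C)(C)OC
Why: Acid-catalysed transketalisation closes the 1,3-dioxane without breaking a C–O bond at C7 or C8, masks both OH groups for steps 12 and 13, and gives a cis-4,5 ring whose small J(4,5) (about 2–3 Hz against 9–10 Hz for the trans ring of the erythro isomer) checks the relative configuration.

Step 10
Reactants: 19 propane-1,3-diol
Product: 20 3-[(tert-butyldimethylsilyl)oxy]propan-1-ol
Conditions: TBSCl (1 equiv), imidazole (1.2 equiv), 19 (4 equiv), THF, 0 °C to rt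
Reagents that add atoms: tert-butyldimethylsilyl chloride, CC(C)(C)[Si](C)(C)Cl
Why: Statistical monosilylation in which a fourfold excess of the cheap, water-soluble diol gives almost only the mono ether and the surplus washes out.

Step 11
Reactants: 20 3-[(tert-butyldimethylsilyl)oxy]propan-1-ol
Product: 21 3-[(tert-butyldimethylsilyl)oxy]propanal
Conditions: TEMPO (0.1 equiv), PhI(OAc)2 (1.1 equiv), CH2Cl2, rt
Reagents that add atoms: none
Why: TEMPO/PhI(OAc)2 (oxoammonium) oxidation stops at the aldehyde under non-basic conditions, so the β-silyloxy group is not eliminated.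

Step 12
Reactants: 18 bromo acetonide; 21 3-[(tert-butyldimethylsilyl)oxy]propanal
Product: 23 1-{3-(benzyloxy)-4-[[(4S,5S)-4-(3,4-dimethoxyphenyl)-2,2-dimethyl-1,3-dioxan-5-yl]oxy]-5-methoxyphenyl}-3-[(tert-butyldimethylsilyl)oxy]propan-1-ol (epimers at the carbinol carbon), via aryllithium 22 (not isolated)
Conditions: n-BuLi (1.1 equiv), THF, −78 °C, 20 min; 21 (1.5 equiv), −78 °C, 1 h; aq NH4Cl
Reagents that add atoms: n-butyllithium, [Li]CCCC (its lithium is held only in 22 and is absent from 23)
Why: Bromine–lithium exchange followed by 1,2-addition, the exchange at −78 °C being far faster than any deprotonation of the fully protected 18, with the new carbinol centre formed as an epimer mixture that step 13 erases.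

Step 13
Reactants: 23 benzylic carbinol
Product: 24 1-{3-(benzyloxy)-4-[[(4S,5S)-4-(3,4-dimethoxyphenyl)-2,2-dimethyl-1,3-dioxan-5-yl]oxy]-5-methoxyphenyl}-3-[(tert-butyldimethylsilyl)oxy]propan-1-one
Conditions: DMP (1.3 equiv), pyridine (3 equiv), CH2Cl2, 0 °C to rt
Reagents that add atoms: none
Why: Dess–Martin oxidation under pyridine buffering converts the only free OH into the aryl ketone without touching the acetonide, silyl or benzyl ethers and without β-elimination.

Step 14
Reactants: 24 protected ketone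
Product: 25 1-{3-(benzyloxy)-4-[[(1S,2S)-1-(3,4-dimethoxyphenyl)-1,3-dihydroxypropan-2-yl]oxy]-5-methoxyphenyl}-3-hydroxypropan-1-one
Conditions: 1 M aq HCl/THF (1:3), rt, monitored by TLC
Reagents that add atoms: none
Why: Mild acid hydrolysis cleaves the TBS ether at Si–O and the acetonide at the ketal carbon, so no bond to C7 or C8 is broken, and dilute acid at rt is too weak to ionise the benzylic alcohol or dehydrate the β-hydroxy ketone.

Step 15
Reactants: 25 benzyl-protected triol ketone
Product: 26 1-{4-[[(1S,2S)-1-(3,4-dimethoxyphenyl)-1,3-dihydroxypropan-2-yl]oxy]-3-hydroxy-5-methoxyphenyl}-3-hydroxypropan-1-one (target, 7S,8S)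
Conditions: H2 (1 atm), 10% Pd/C, EtOAc, rt, stopped when 25 is consumed
Reagents that add atoms: none
Why: Catalytic hydrogenolysis cleaves the aryl benzyl ether much faster than the electron-rich aryl ketone or the secondary benzylic alcohol is reduced in neutral EtOAc at 1 atm, so (7S,8S) is unchanged.

## Compound list

1 | 2-hydroxy-3-methoxybenzaldehyde (o-vanillin) | COc1cccc(C=O)c1O | starting material
2 | 5-bromo-2-hydroxy-3-methoxybenzaldehyde | COc1cc(Br)cc(C=O)c1O | intermediate
3 | tert-butyl bromoacetate | CC(C)(C)OC(=O)CBr | starting material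
4 | tert-butyl 2-(4-bromo-2-formyl-6-methoxyphenoxy)acetate | COc1cc(Br)cc(C=O)c1OCC(=O)OC(C)(C)C | intermediate
5 | tert-butyl 2-[4-bromo-2-(formyloxy)-6-methoxyphenoxy]acetate (aryl formate) | COc1cc(Br)cc(OC=O)c1OCC(=O)OC(C)(C)C | intermediate
6 | tert-butyl 2-(4-bromo-2-hydroxy-6-methoxyphenoxy)acetate | COc1cc(Br)cc(O)c1OCC(=O)OC(C)(C)C | intermediate
7 | tert-butyl 2-[2-(benzyloxy)-4-bromo-6-methoxyphenoxy]acetate | COc1cc(Br)cc(OCc2ccccc2)c1OCC(=O)OC(C)(C)C | intermediate
8 | 2-[2-(benzyloxy)-4-bromo-6-methoxyphenoxy]acetic acid | COc1cc(Br)cc(OCc2ccccc2)c1OCC(=O)O | intermediate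
9 | (R)-4-benzyl-1,3-oxazolidin-2-one | O=C1N[C@H](Cc2ccccc2)CO1 | starting material
10 | 2-[2-(benzyloxy)-4-bromo-6-methoxyphenoxy]acetic pivalic anhydride | COc1cc(Br)cc(OCc2ccccc2)c1OCC(=O)OC(=O)C(C)(C)C | intermediate
11 | (R)-4-benzyl-3-{2-[2-(benzyloxy)-4-bromo-6-methoxyphenoxy]acetyl}-1,3-oxazolidin-2-one | COc1cc(Br)cc(OCc2ccccc2)c1OCC(=O)N3[C@H](Cc4ccccc4)COC3=O | intermediate
12 | 3,4-dimethoxybenzaldehyde (veratraldehyde) | COc1ccc(C=O)cc1OC | starting material
13 | (Z)-dibutylboron enolate of 11 | CCCCB(CCCC)O/C(=C\Oc1c(OCc2ccccc2)cc(Br)cc1OC)N3[C@H](Cc4ccccc4)COC3=O | intermediate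
14 | O-dibutylboryl aldolate of 15 | COc1ccc([C@H](OB(CCCC)CCCC)[C@H](C(=O)N2[C@H](Cc3ccccc3)COC2=O)Oc4c(OCc5ccccc5)cc(Br)cc4OC)cc1OC | intermediate
15 | (R)-4-benzyl-3-{(2R,3S)-2-[2-(benzyloxy)-4-bromo-6-methoxyphenoxy]-3-(3,4-dimethoxyphenyl)-3-hydroxypropanoyl}-1,3-oxazolidin-2-one | COc1ccc([C@H](O)[C@H](C(=O)N2[C@H](Cc3ccccc3)COC2=O)Oc4c(OCc5ccccc5)cc(Br)cc4OC)cc1OC | intermediate
16 | (2R,3S)-2-[2-(benzyloxy)-4-bromo-6-methoxyphenoxy]-3-(3,4-dimethoxyphenyl)-3-hydroxypropanal | COc1ccc([C@H](O)[C@H](C=O)Oc2c(OCc3ccccc3)cc(Br)cc2OC)cc1OC | intermediate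
17 | (1S,2S)-2-[2-(benzyloxy)-4-bromo-6-methoxyphenoxy]-1-(3,4-dimethoxyphenyl)propane-1,3-diol | COc1ccc([C@H](O)[C@H](CO)Oc2c(OCc3ccccc3)cc(Br)cc2OC)cc1OC | intermediate
18 | (4S,5S)-5-[2-(benzyloxy)-4-bromo-6-methoxyphenoxy]-4-(3,4-dimethoxyphenyl)-2,2-dimethyl-1,3-dioxane | COc1ccc([C@@H]2OC(C)(C)OC[C@@H]2Oc3c(OCc4ccccc4)cc(Br)cc3OC)cc1OC | intermediate
19 | propane-1,3-diol | OCCCO | starting material
20 | 3-[(tert-butyldimethylsilyl)oxy]propan-1-ol | CC(C)(C)[Si](C)(C)OCCCO | intermediate
21 | 3-[(tert-butyldimethylsilyl)oxy]propanal | CC(C)(C)[Si](C)(C)OCCC=O | intermediate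
22 | aryllithium from 18 (Li in place of Br) | COc1ccc([C@@H]2OC(C)(C)OC[C@@H]2Oc3c(OCc4ccccc4)cc([Li])cc3OC)cc1OC | intermediate
23 | 1-{3-(benzyloxy)-4-[[(4S,5S)-4-(3,4-dimethoxyphenyl)-2,2-dimethyl-1,3-dioxan-5-yl]oxy]-5-methoxyphenyl}-3-[(tert-butyldimethylsilyl)oxy]propan-1-ol (carbinol epimers) | COc1ccc([C@@H]2OC(C)(C)OC[C@@H]2Oc3c(OCc4ccccc4)cc(C(O)CCO[Si](C)(C)C(C)(C)C)cc3OC)cc1OC | intermediate
24 | 1-{3-(benzyloxy)-4-[[(4S,5S)-4-(3,4-dimethoxyphenyl)-2,2-dimethyl-1,3-dioxan-5-yl]oxy]-5-methoxyphenyl}-3-[(tert-butyldimethylsilyl)oxy]propan-1-one | COc1ccc([C@@H]2OC(C)(C)OC[C@@H]2Oc3c(OCc4ccccc4)cc(C(=O)CCO[Si](C)(C)C(C)(C)C)cc3OC)cc1OC | intermediate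
25 | 1-{3-(benzyloxy)-4-[[(1S,2S)-1-(3,4-dimethoxyphenyl)-1,3-dihydroxypropan-2-yl]oxy]-5-methoxyphenyl}-3-hydroxypropan-1-one | COc1ccc([C@H](O)[C@H](CO)Oc2c(OCc3ccccc3)cc(C(=O)CCO)cc2OC)cc1OC | intermediate
26 | 1-{4-[[(1S,2S)-1-(3,4-dimethoxyphenyl)-1,3-dihydroxypropan-2-yl]oxy]-3-hydroxy-5-methoxyphenyl}-3-hydroxypropan-1-one (CNP0188882.1) | COc1ccc([C@H](O)[C@H](CO)Oc2c(O)cc(C(=O)CCO)cc2OC)cc1OC | target

## Step count and risks

- **Total step count:** 15.
- **Longest linear sequence:** 13 (steps 1–9 and 12–15, from o-vanillin). Steps 10–11 form the two-step side branch.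

**Step 7 (aldol).** The 2,6-disubstituted aryloxy group crowds the boron enolate and veratraldehyde is a deactivated electrophile, so conversion or diastereoselectivity may be poor. The fallback sets out from acid 8 and comes back at diol 17.
- Acid 8 is coupled (EDC·HCl, DMAP, CH2Cl2) with commercial (R)-4-benzyl-1,3-thiazolidine-2-thione to give the N-acyl thiazolidinethione F1.
- Soft enolisation with TiCl4/iPr2NEt/NMP (CH2Cl2, −78 to 0 °C) and addition of 12 goes through the non-chelated chair and should give the same (2R,3S) sense in the thiazolidinethione syn-aldol adduct F2. The more Lewis-acidic titanium activates the electron-rich aldehyde better, and minor diastereomers are removed by chromatography.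
- The very labile auxiliary is then displaced with NaBH4 (THF/EtOH, 0 °C) to give 17.

**Step 12 (aryllithium addition).** The basic aryllithium may enolise aldehyde 21 or trigger β-elimination, and 21 itself does not store well. The fallback sets out from bromide 18, with alcohol 20 as the C3 source, and comes back at ketone 24, bypassing 23 and step 13.
- Alcohol 20 is oxidised (TEMPO, PhI(OAc)2, MeCN/H2O) to 3-[(tert-butyldimethylsilyl)oxy]propanoic acid F3.
- F3 is coupled (EDC·HCl, MeONHMe·HCl, N-methylmorpholine) to the shelf-stable, much less acidic Weinreb amide F4.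
- Aryllithium 22, made from 18 as before, acylates on F4 at −78 °C, and the chelated adduct collapses to 24 only on quench.

**Step 3 (Baeyer–Villiger and phenol release).** Aryl migration on the bromo-deactivated ring may compete with oxidation to the acid. The freed phenol also sits next to an ester and could lactonise to a benzodioxinone. The fallback sets out from 2 and comes back at 7, so no phenol ever neighbours an ester and the migrating ring carries a better donor.
- 2 is protected (MOMCl, iPr2NEt, CH2Cl2) as 5-bromo-3-methoxy-2-(methoxymethoxy)benzaldehyde F5.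
- F5 is oxidised (mCPBA, CH2Cl2) to 5-bromo-3-methoxy-2-(methoxymethoxy)phenyl formate F6.
- F6 is methanolysed (cat. K2CO3, MeOH) to 5-bromo-3-methoxy-2-(methoxymethoxy)phenol F7.
- F7 is benzylated (BnBr, K2CO3, DMF) to 1-(benzyloxy)-5-bromo-3-methoxy-2-(methoxymethoxy)benzene F8.
- F8 is freed from MOM (HCl, MeOH, 40 °C) to give 2-(benzyloxy)-4-bromo-6-methoxyphenol F9.
- F9 is alkylated with 3 (K2CO3, DMF, 50 °C) to give 7.

## Further compounds

F1 | step 7 | 2-[2-(benzyloxy)-4-bromo-6-methoxyphenoxy]-1-[(4R)-4-benzyl-2-thioxo-1,3-thiazolidin-3-yl]ethan-1-one | COc1cc(Br)cc(OCc2ccccc2)c1OCC(=O)N3[C@H](Cc4ccccc4)CSC3=S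
F2 | step 7 | (2R,3S)-2-[2-(benzyloxy)-4-bromo-6-methoxyphenoxy]-1-[(4R)-4-benzyl-2-thioxo-1,3-thiazolidin-3-yl]-3-(3,4-dimethoxyphenyl)-3-hydroxypropan-1-one | COc1ccc([C@H](O)[C@H](C(=O)N2[C@H](Cc3ccccc3)CSC2=S)Oc4c(OCc5ccccc5)cc(Br)cc4OC)cc1OC
F3 | step 12 | 3-[(tert-butyldimethylsilyl)oxy]propanoic acid | CC(C)(C)[Si](C)(C)OCCC(=O)O
F4 | step 12 | 3-[(tert-butyldimethylsilyl)oxy]-N-methoxy-N-methylpropanamide | CON(C)C(=O)CCO[Si](C)(C)C(C)(C)C
F5 | step 3 | 5-bromo-3-methoxy-2-(methoxymethoxy)benzaldehyde | COCOc1c(C=O)cc(Br)cc1OC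
F6 | step 3 | 5-bromo-3-methoxy-2-(methoxymethoxy)phenyl formate | COCOc1c(OC=O)cc(Br)cc1OC
F7 | step 3 | 5-bromo-3-methoxy-2-(methoxymethoxy)phenol | COCOc1c(O)cc(Br)cc1OC
F8 | step 3 | 1-(benzyloxy)-5-bromo-3-methoxy-2-(methoxymethoxy)benzene | COCOc1c(OCc2ccccc2)cc(Br)cc1OC
F9 | step 3 | 2-(benzyloxy)-4-bromo-6-methoxyphenol | COc1cc(Br)cc(OCc2ccccc2)c1O
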